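**Retrosynthetic overview**
1. Target 16 ⇐ tetrabenzyl ether 15 (global hydrogenolysis); 15 ⇐ enol silane 12 + 4-(benzyloxy)benzaldehyde 13 by an asymmetric aldol/SNAr annulation that forms C3–C2 and O1–C8a and closes the flavanone pyranone ring last.
2. Enabling feature: the C4 carbonyl carbon sits on C4a of ring A, ortho to C8a, so the one acetyl group supplies the C3 nucleophile and also activates a C8a–F bond for ipso attack by the aldehyde-derived oxygen; the base-labile C2 stereocentre is therefore made in the penultimate step.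
3. 12 ⇐ ketone 11 ⇐ Ullmann C–O coupling (C6–O bond of the diaryl ether) of phenol 6 with 4'-iodoflavone 10.
4. 6 ⇐ 5-fluoro-1,2,3-trimethoxybenzene 1 (acylation, chelation-controlled bis-demethylation, O-3/O-2 differentiation); 10 ⇐ acetophenone 7 + 4-iodobenzaldehyde 8 (chalcone, oxidative cyclisation).
5. Ring order: flavone pyranone ring (step 6), then the diaryl ether (step 7), then the flavanone pyranone ring (step 9); all benzene rings are bought.

Key step: step 9

Assumption: 1 and 7 are taken as catalogue compounds. The enantiomer of the aldol catalyst in step 9 (from D- or L-tryptophan) is the one that directs attack to the Si face of the aldehyde, which corresponds to the 2S configuration of the target.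

**Route**

Step 1
Reactants: 1 5-fluoro-1,2,3-trimethoxybenzene
Product: 2 1-(6-fluoro-2,3,4-trimethoxyphenyl)ethanone
Conditions: AcCl, AlCl3, CH2Cl2, −10 → 0 °C
Reagents that add atoms: acetyl chloride CC(=O)Cl
Why: Friedel–Crafts acylation; the two free ring positions of 1 are equivalent (para to one methoxy group, ortho to fluorine), so a single ketone should form.

Step 2
Reactants: 2 1-(6-fluoro-2,3,4-trimethoxyphenyl)ethanone
Product: 3 1-(6-fluoro-2,3-dihydroxy-4-methoxyphenyl)ethanone
Conditions: BCl3 (3 equiv), CH2Cl2, −78 °C → rt; aqueous work-up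
Reagents that add atoms: none
Why: Chelation-controlled Lewis-acid ether cleavage; boron bound to the ketone cleaves the ortho methoxy group through a six-membered chelate and the resulting aryloxyborane cleaves the neighbouring methoxy group through a five-membered borate, while the remote 4-methoxy group has no such assistance and should survive.

Step 3
Reactants: 3 1-(6-fluoro-2,3-dihydroxy-4-methoxyphenyl)ethanone
Product: 5 1-[2-(benzyloxy)-6-fluoro-4-methoxy-3-(prop-2-en-1-yloxy)phenyl]ethanone, via 3-O-allyl ether 4 (not isolated)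
Conditions: NaH (2.05 equiv), DMF, 0 °C; allyl bromide (1.0 equiv), 0 °C → rt; then BnBr (1.3 equiv), 50 °C
Reagents that add atoms: allyl bromide C=CCBr; benzyl bromide BrCc1ccccc1
Why: Sequential Williamson etherification of the catechol dianion; the non-chelated, more basic O-3 should take the limiting allyl bromide first and the ketone-chelated O-2 phenoxide is benzylated on warming, which places benzyl on the oxygen that becomes the 5-oxygen of the flavanone.

Step 4
Reactants: 5 1-[2-(benzyloxy)-6-fluoro-4-methoxy-3-(prop-2-en-1-yloxy)phenyl]ethanone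
Product: 6 1-[2-(benzyloxy)-6-fluoro-3-hydroxy-4-methoxyphenyl]ethanone
Conditions: Pd(PPh3)4 (3 mol %), morpholine (3 equiv), THF, rt
Reagents that add atoms: none
Why: Tsuji–Trost-type Pd(0) deallylation; the allyl aryl ether ionises to a π-allylpalladium complex that morpholine captures, and the benzyl ether, aryl fluoride and ketone should be untouched.

Step 5
Reactants: 7 1-[2,4-bis(benzyloxy)-6-hydroxyphenyl]ethanone; 8 4-iodobenzaldehyde
Product: 9 (E)-1-[2,4-bis(benzyloxy)-6-hydroxyphenyl]-3-(4-iodophenyl)prop-2-en-1-one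
Conditions: KOH (aq), EtOH/THF, rt
Reagents that add atoms: none
Why: Claisen–Schmidt condensation; the methyl ketone enolate adds to the non-enolisable aldehyde and the aldol dehydrates to the conjugated E-chalcone.

Step 6
Reactants: 9 (E)-1-[2,4-bis(benzyloxy)-6-hydroxyphenyl]-3-(4-iodophenyl)prop-2-en-1-one
Product: 10 5,7-bis(benzyloxy)-2-(4-iodophenyl)-4H-chromen-4-one
Conditions: I2 (10 mol %), DMSO, 120 °C
Reagents that add atoms: none
Why: Iodine-catalysed oxidative cyclisation of a 2'-hydroxychalcone; oxa-Michael ring closure and iodination–elimination at C3 give the flavone with DMSO as terminal oxidant, and the aryl iodide and benzyl ethers should be inert.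

Step 7
Reactants: 6 1-[2-(benzyloxy)-6-fluoro-3-hydroxy-4-methoxyphenyl]ethanone; 10 5,7-bis(benzyloxy)-2-(4-iodophenyl)-4H-chromen-4-one
Product: 11 1-[2-(benzyloxy)-3-{4-[5,7-bis(benzyloxy)-4-oxo-4H-chromen-2-yl]phenoxy}-6-fluoro-4-methoxyphenyl]ethanone
Conditions: CuI (10 mol %), picolinic acid (20 mol %), K3PO4 (2 equiv), DMSO, 85 °C, N2
Reagents that add atoms: none
Why: Ullmann-type copper-catalysed C–O coupling with a picolinate ligand, a system suited to ortho-disubstituted phenols and aryl iodides; the C–F bond does not enter the copper cycle and is deactivated toward SNAr by the para phenoxide/aryloxy oxygen.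

Step 8
Reactants: 11 1-[2-(benzyloxy)-3-{4-[5,7-bis(benzyloxy)-4-oxo-4H-chromen-2-yl]phenoxy}-6-fluoro-4-methoxyphenyl]ethanone
Product: 12 5,7-bis(benzyloxy)-2-[4-(2-(benzyloxy)-4-fluoro-6-methoxy-3-{1-[(trimethylsilyl)oxy]ethenyl}phenoxy)phenyl]-4H-chromen-4-one
Conditions: TMSOTf (1.3 equiv), Et3N (2 equiv), CH2Cl2, 0 °C; non-aqueous work-up, used crude
Reagents that add atoms: trimethylsilyl trifluoromethanesulfonate C[Si](C)(C)OS(=O)(=O)C(F)(F)F
Why: Soft enolisation and O-silylation; the acetyl group is the only enolisable carbonyl, so the terminal trimethylsilyl enol ether should form cleanly.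

Step 9
Reactants: 12 5,7-bis(benzyloxy)-2-[4-(2-(benzyloxy)-4-fluoro-6-methoxy-3-{1-[(trimethylsilyl)oxy]ethenyl}phenoxy)phenyl]-4H-chromen-4-one; 13 4-(benzyloxy)benzaldehyde
Product: 15 (2S)-5-(benzyloxy)-2-[4-(benzyloxy)phenyl]-6-{4-[5,7-bis(benzyloxy)-4-oxo-4H-chromen-2-yl]phenoxy}-7-methoxy-2,3-dihydro-4H-chromen-4-one, via silyl aldol ether 14 (not isolated)
Conditions: N-tosyltryptophan-derived B-n-butyl-1,3,2-oxazaborolidin-5-one (20–30 mol %, Si-face-directing enantiomer), 13 (1.2 equiv), EtCN/CH2Cl2, −78 °C until 12 is consumed; then TBAT (0.4 equiv), THF, −78 → 0 °C, same flask; pH 7 buffer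
Reagents that add atoms: none
Why: Proposed new method: a chiral-Lewis-acid Mukaiyama aldol is telescoped with a fluoride-relay SNAr, so that 12 acts as a four-atom C3=C4–C4a=C8a(F) unit and the aldehyde C=O as the two-atom partner of a formal asymmetric oxa-[4+2] annulation; the boron catalyst binds the aldehyde, C3 of 12 adds to its exposed Si face through an open transition state, and silyl transfer gives the (S)-β-silyloxy ketone 14. Fluoride then cleaves the O–Si bond, the C2 alkoxide adds to C8a ipso to fluorine to give a dearomatised Meisenheimer adduct stabilised as the C4 enolate, and loss of fluoride rearomatises ring A while the expelled fluoride desilylates the next molecule of 14, with volatile Me3SiF as the sink. The closest known reaction types are the oxazaborolidinone-catalysed Mukaiyama aldol of aryl methyl ketone enol silanes with aromatic aldehydes, the fluoride-catalysed etherification of activated aryl fluorides with silyl ethers, and the SNAr ring closure of 2-fluoroaryl 1,3-dicarbonyl compounds to chromones. The pyranone ring closes by a six-membered addition–elimination at sp2 C8a (formally 6-endo with respect to the C8a=C4a–C4=O acceptor), and the only new stereocentre, C2, is fixed by the catalyst in the C–C bond formation and is not touched when its oxygen is arylated. The step needs ring closure to outrun retro-aldol cleavage and β-elimination of the aldolate and needs the enol silane to choose the aldehyde over the flavone carbonyl; the catalytic fluoride relay keeps the alkoxide at a low stationary concentration, the C4 carbonyl holds the C2 oxygen next to the activated C8a–F bond, the 5-benzyl ether prevents a deactivating phenoxide, and the flavone carbonyl is a vinylogous ester that does not accept enol silanes.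

Step 10
Reactants: 15 (2S)-5-(benzyloxy)-2-[4-(benzyloxy)phenyl]-6-{4-[5,7-bis(benzyloxy)-4-oxo-4H-chromen-2-yl]phenoxy}-7-methoxy-2,3-dihydro-4H-chromen-4-one
Product: 16 (2S)-6-[4-(5,7-dihydroxy-4-oxo-4H-chromen-2-yl)phenoxy]-5-hydroxy-2-(4-hydroxyphenyl)-7-methoxy-2,3-dihydro-4H-chromen-4-one (target CNP0269971.1)
Conditions: H2 (1 atm), 10 % Pd/C, THF/EtOAc, rt, stopped when debenzylation is complete
Reagents that add atoms: none
Why: Catalytic hydrogenolysis of the four aryl benzyl ethers under neutral conditions, which should leave the methyl ether, the diaryl ether, the flavone C2=C3 bond and the base-sensitive C2 stereocentre untouched.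

**Compound list**
1 | 5-fluoro-1,2,3-trimethoxybenzene | COc1cc(F)cc(OC)c1OC | starting material
2 | 1-(6-fluoro-2,3,4-trimethoxyphenyl)ethanone | CC(=O)c1c(F)cc(OC)c(OC)c1OC | intermediate
3 | 1-(6-fluoro-2,3-dihydroxy-4-methoxyphenyl)ethanone | CC(=O)c1c(F)cc(OC)c(O)c1O | intermediate
4 | 1-[6-fluoro-2-hydroxy-4-methoxy-3-(prop-2-en-1-yloxy)phenyl]ethanone (3-O-allyl ether, not isolated) | CC(=O)c1c(F)cc(OC)c(OCC=C)c1O | intermediate
5 | 1-[2-(benzyloxy)-6-fluoro-4-methoxy-3-(prop-2-en-1-yloxy)phenyl]ethanone | CC(=O)c1c(F)cc(OC)c(OCC=C)c1OCc1ccccc1 | intermediate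
6 | 1-[2-(benzyloxy)-6-fluoro-3-hydroxy-4-methoxyphenyl]ethanone | CC(=O)c1c(F)cc(OC)c(O)c1OCc1ccccc1 | intermediate
7 | 1-[2,4-bis(benzyloxy)-6-hydroxyphenyl]ethanone | CC(=O)c1c(O)cc(OCc2ccccc2)cc1OCc1ccccc1 | starting material
8 | 4-iodobenzaldehyde | O=Cc1ccc(I)cc1 | starting material
9 | (E)-1-[2,4-bis(benzyloxy)-6-hydroxyphenyl]-3-(4-iodophenyl)prop-2-en-1-one | O=C(/C=C/c1ccc(I)cc1)c1c(O)cc(OCc2ccccc2)cc1OCc1ccccc1 | intermediate
10 | 5,7-bis(benzyloxy)-2-(4-iodophenyl)-4H-chromen-4-one | O=c1cc(-c2ccc(I)cc2)oc2cc(OCc3ccccc3)cc(OCc3ccccc3)c12 | intermediate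
11 | 1-[2-(benzyloxy)-3-{4-[5,7-bis(benzyloxy)-4-oxo-4H-chromen-2-yl]phenoxy}-6-fluoro-4-methoxyphenyl]ethanone | CC(=O)c1c(F)cc(OC)c(Oc2ccc(-c3cc(=O)c4c(OCc5ccccc5)cc(OCc5ccccc5)cc4o3)cc2)c1OCc1ccccc1 | intermediate
12 | 5,7-bis(benzyloxy)-2-[4-(2-(benzyloxy)-4-fluoro-6-methoxy-3-{1-[(trimethylsilyl)oxy]ethenyl}phenoxy)phenyl]-4H-chromen-4-one (trimethylsilyl enol ether of 11) | C=C(O[Si](C)(C)C)c1c(F)cc(OC)c(Oc2ccc(-c3cc(=O)c4c(OCc5ccccc5)cc(OCc5ccccc5)cc4o3)cc2)c1OCc1ccccc1 | intermediate
13 | 4-(benzyloxy)benzaldehyde | O=Cc1ccc(OCc2ccccc2)cc1 | starting material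
14 | (3S)-1-[2-(benzyloxy)-3-{4-[5,7-bis(benzyloxy)-4-oxo-4H-chromen-2-yl]phenoxy}-6-fluoro-4-methoxyphenyl]-3-[4-(benzyloxy)phenyl]-3-[(trimethylsilyl)oxy]propan-1-one (silyl aldol ether, not isolated) | O=C(C[C@@H](c1ccc(OCc2ccccc2)cc1)O[Si](C)(C)C)c1c(F)cc(OC)c(Oc2ccc(-c3cc(=O)c4c(OCc5ccccc5)cc(OCc5ccccc5)cc4o3)cc2)c1OCc1ccccc1 | intermediate
15 | (2S)-5-(benzyloxy)-2-[4-(benzyloxy)phenyl]-6-{4-[5,7-bis(benzyloxy)-4-oxo-4H-chromen-2-yl]phenoxy}-7-methoxy-2,3-dihydro-4H-chromen-4-one | COc1cc2c(c(OCc3ccccc3)c1Oc1ccc(-c3cc(=O)c4c(OCc5ccccc5)cc(OCc5ccccc5)cc4o3)cc1)C(=O)C[C@@H](c1ccc(OCc3ccccc3)cc1)O2 | intermediate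
16 | (2S)-6-[4-(5,7-dihydroxy-4-oxo-4H-chromen-2-yl)phenoxy]-5-hydroxy-2-(4-hydroxyphenyl)-7-methoxy-2,3-dihydro-4H-chromen-4-one | COc1cc2c(c(O)c1Oc1ccc(-c3cc(=O)c4c(O)cc(O)cc4o3)cc1)C(=O)C[C@@H](c1ccc(O)cc1)O2 | target

**Step count and risks**
Total steps: 10. Longest linear sequence: 8 (steps 1–4, then 7–10).

Steps most likely to fail:

Step 9 (the step under the label "Proposed new method:"). Retro-aldol cleavage or β-elimination of the fluoride-released aldolate may outrun ring closure, which would cost material and erode enantiopurity through re-addition. The Lewis-basic flavone carbonyl may also sequester the boron catalyst. The fallback uses known reaction types only, sets out from 11 and returns at 15. Ketone 11 is formylated at the methyl group with ethyl formate and sodium hydride in THF, and the sodium enolate is warmed in DMF so that its oxygen displaces the ortho fluorine, as in the cyclisation of 2-fluoroaryl 1,3-diketones to flavones. This should give 5-(benzyloxy)-6-{4-[5,7-bis(benzyloxy)-4-oxo-4H-chromen-2-yl]phenoxy}-7-methoxy-4H-chromen-4-one F1. A palladium(II)/tert-butyl-pyridine-oxazoline-catalysed asymmetric conjugate addition of 4-(benzyloxy)phenylboronic acid to the 2-unsubstituted chromone of F1 (ligand enantiomer chosen for 2S; base-free, aqueous 1,2-dichloroethane, 60 °C) should then give 15. The 2-aryl-substituted flavone unit is not an acceptor under these conditions. In this variant O1–C8a is formed first and C2 is set when the C2–aryl bond is made.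

Step 7. Reductive C–O coupling of the doubly ortho-substituted phenoxide may be slow, and intermolecular displacement of the ketone-activated fluorine or aldol self-condensation may compete in hot basic DMSO. The fallback sets out from 10 and returns at 11. Iodide 10 is oxidised with mCPBA/TsOH in MeCN and the iodine(III) intermediate is trapped with 1,3,5-trimethoxybenzene to give [4-(5,7-bis(benzyloxy)-4-oxo-4H-chromen-2-yl)phenyl](2,4,6-trimethoxyphenyl)iodonium 4-methylbenzenesulfonate F2. Metal-free O-arylation of 6 with F2 (Cs2CO3, MeCN, rt to 40 °C) proceeds by ligand coupling at iodine, in which the electron-rich trimethoxyphenyl group stays on iodine, and should give 11 without heating.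

Step 3. Discrimination between O-3 and O-2 in the first alkylation may be incomplete, or allyl bromide may carry over into the benzylation, giving regioisomeric and mixed ethers. The fallback sets out from 3 and returns at 6, so steps 3 and 4 are then not needed. Kinetic acetalisation of the non-chelated hydroxyl under amine-base conditions (MOMCl, i-Pr2NEt, CH2Cl2, 0 °C), which cannot break the ketone chelate of O-2, should give 1-[6-fluoro-2-hydroxy-4-methoxy-3-(methoxymethoxy)phenyl]ethanone F3, which is isolated and purified. Benzylation (BnBr, K2CO3, DMF, 60 °C) gives 1-[2-(benzyloxy)-6-fluoro-4-methoxy-3-(methoxymethoxy)phenyl]ethanone F4, and acetal cleavage (HCl, MeOH, 40 °C) should then give 6.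

**Further compounds**
F1 | step 9 | 5-(benzyloxy)-6-{4-[5,7-bis(benzyloxy)-4-oxo-4H-chromen-2-yl]phenoxy}-7-methoxy-4H-chromen-4-one | COc1cc2occc(=O)c2c(OCc2ccccc2)c1Oc1ccc(-c2cc(=O)c3c(OCc4ccccc4)cc(OCc4ccccc4)cc3o2)cc1
F2 | step 7 | [4-(5,7-bis(benzyloxy)-4-oxo-4H-chromen-2-yl)phenyl](2,4,6-trimethoxyphenyl)iodonium 4-methylbenzenesulfonate | COc1cc(OC)c([I+]c2ccc(-c3cc(=O)c4c(OCc5ccccc5)cc(OCc5ccccc5)cc4o3)cc2)c(OC)c1.Cc1ccc(cc1)S(=O)(=O)[O-]
F3 | step 3 | 1-[6-fluoro-2-hydroxy-4-methoxy-3-(methoxymethoxy)phenyl]ethanone | CC(=O)c1c(F)cc(OC)c(OCOC)c1O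
F4 | step 3 | 1-[2-(benzyloxy)-6-fluoro-4-methoxy-3-(methoxymethoxy)phenyl]ethanone | CC(=O)c1c(F)cc(OC)c(OCOC)c1OCc1ccccc1
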